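**Plan**

- Retrosynthesis cuts, in order: the C1'–C6 bond (side-chain CH2 to the ring carbinol carbon), giving a ring C6 enolate and a chiral primary triflate; then the C6–O bond (α'-hydroxylation of (S)-4-silyloxycyclohex-2-enone); then C1'–C2' of the chain (methylene transfer to (Z)-hexadec-9-enal).
- Forward: the six-membered ring is bought as a ketal enone, made chiral at C4 and oxygenated at C6; the C17 chain is built from the C16 Z-enal; the two are joined at C6 in step 9; one deprotection ends the route.
- Enabling feature: C6 is an acyloin carbon lying between the C1 carbonyl and the C5 methylene of the cyclohex-2-enone ring. With its oxygen in place and one hydrogen left it gives a tetrasubstituted 2-oxy dienolate (O–C1=C6 beside C2=C3) that is nucleophilic only at C6, with the C4 oxygen 1,3 to it across C5.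
- Stereochemistry: C4 by asymmetric transfer hydrogenation; C6 relayed from C4 (alkylation anti to C4–OSi, which puts the two ring oxygens cis); C2' by hydrolytic kinetic resolution; the Z-alkene is bought.

Key step: step 9

Remark: the ring is numbered as cyclohex-2-en-1-one (C1 carbonyl, C4 and C6 carbinol carbons) and the chain C1'–C17'; the target is (4S,6R)-4,6-dihydroxy-6-[(2S,10Z)-2-hydroxyheptadec-10-en-1-yl]cyclohex-2-en-1-one.
Remark: the sense of the kinetic resolution in step 7 is assigned by analogy with simple 1,2-epoxyalkanes ((R,R)-catalyst hydrolyses the (S)-epoxide); the configuration of 10 should be confirmed (Mosher ester) and the antipodal catalyst used if it proves opposite.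
Remark: the 1-ethoxyethyl acetal carbon is carried as a mixture of epimers, and the C6 configuration of 6 and 7 is of no consequence because it is erased in step 9.

**Step 1**
Reactants: 1 1,4-dioxaspiro[4.5]dec-6-en-8-one
Product: 2 (8S)-1,4-dioxaspiro[4.5]dec-6-en-8-ol
Conditions: RuCl[(S,S)-TsDPEN](p-cymene) (1 mol %), HCO2Na, n-Bu4NCl (cat.), CH2Cl2/H2O, rt
Reagents that add atoms: none
Why: Noyori-type asymmetric transfer hydrogenation should reduce the enone carbonyl 1,2-selectively, the ring alkene taking the role of the aryl group of an aryl ketone, so that the (S,S)-catalyst sets the (8S) carbinol centre while the ketal survives the neutral two-phase medium.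

**Step 2**
Reactants: 2 (8S)-1,4-dioxaspiro[4.5]dec-6-en-8-ol
Product: 3 tert-butyl{[(8S)-1,4-dioxaspiro[4.5]dec-6-en-8-yl]oxy}dimethylsilane
Conditions: TBSCl, imidazole, DMF, rt
Reagents that add atoms: tert-butyldimethylsilyl chloride, CC(C)(C)[Si](C)(C)Cl
Why: Imidazole-promoted silylation of the secondary allylic alcohol is standard and does not touch the stereocentre.

**Step 3**
Reactants: 3 tert-butyl{[(8S)-1,4-dioxaspiro[4.5]dec-6-en-8-yl]oxy}dimethylsilane
Product: 4 (4S)-4-[(tert-butyldimethylsilyl)oxy]cyclohex-2-en-1-one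
Conditions: montmorillonite K-10, wet CH2Cl2, rt
Reagents that add atoms: water, O
Why: Acid-clay hydrolysis of the allylic ketal (ketal deprotection) is fast because the oxocarbenium ion is allylic, and should leave the secondary TBS ether and the carbinol centre intact.

**Step 4**
Reactants: 4 (4S)-4-[(tert-butyldimethylsilyl)oxy]cyclohex-2-en-1-one
Product: 6 (4S,6S)-4-[(tert-butyldimethylsilyl)oxy]-6-hydroxycyclohex-2-en-1-one, via potassium dienolate 5 (not isolated)
Conditions: KHMDS, THF, −78 °C; then 2-(phenylsulfonyl)-3-phenyloxaziridine, −78 °C; AcOH quench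
Reagents that add atoms: 2-(phenylsulfonyl)-3-phenyloxaziridine, O=S(=O)(c1ccccc1)N1OC1c1ccccc1
Why: Kinetic α'-deprotonation gives the cross-conjugated dienolate, which takes up oxygen at C6 from the N-sulfonyloxaziridine (Davis enolate hydroxylation), expected mainly anti to the C4 silyloxy group.

**Step 5**
Reactants: 6 (4S,6S)-4-[(tert-butyldimethylsilyl)oxy]-6-hydroxycyclohex-2-en-1-one
Product: 7 (4S,6S)-4-[(tert-butyldimethylsilyl)oxy]-6-(1-ethoxyethoxy)cyclohex-2-en-1-one
Conditions: ethyl vinyl ether, PPTS (cat.), CH2Cl2, 0 °C → rt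
Reagents that add atoms: ethyl vinyl ether, C=COCC
Why: Acid-catalysed addition of the hydroxyl to the vinyl ether gives a small, base-stable acetal that, unlike a silyl group, cannot shift from oxygen to oxygen in the later enolate and comes off under very mild acid.

**Step 6**
Reactants: 8 (Z)-hexadec-9-enal
Product: 9 rac-2-[(Z)-pentadec-8-en-1-yl]oxirane
Conditions: Me3S+ I−, n-BuLi, THF, −10 °C; then 8, −10 °C → rt
Reagents that add atoms: trimethylsulfonium iodide, C[S+](C)C.[I-]
Why: Corey–Chaykovsky methylene transfer from the sulfonium ylide to the aldehyde gives the terminal epoxide; at low temperature the ylide should add faster than it enolises the aldehyde and it leaves the Z-alkene alone.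

**Step 7**
Reactants: 9 rac-2-[(Z)-pentadec-8-en-1-yl]oxirane
Product: 10 (2S,10Z)-heptadec-10-ene-1,2-diol
Conditions: (R,R)-(salen)Co(III)OAc (0.5 mol %), H2O (0.45 equiv), THF (min.), 0 °C → rt
Reagents that add atoms: water, O
Why: In the hydrolytic kinetic resolution of a terminal epoxide the (R,R)-catalyst should hydrolyse the (S)-epoxide selectively by attack of water at C1, so C2 keeps its configuration and the (S)-diol forms with water as the limiting reagent.

**Step 8**
Reactants: 10 (2S,10Z)-heptadec-10-ene-1,2-diol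
Product: 12 (2S,10Z)-2-[(tert-butyldimethylsilyl)oxy]heptadec-10-en-1-yl trifluoromethanesulfonate, via hydroxy triflate 11 (not isolated)
Conditions: Tf2O (1.05 equiv), 2,6-lutidine, CH2Cl2, −78 °C; then TBSOTf, −78 → −40 °C; cold work-up, used at once
Reagents that add atoms: trifluoromethanesulfonic anhydride, O=S(=O)(OS(=O)(=O)C(F)(F)F)C(F)(F)F; tert-butyldimethylsilyl trifluoromethanesulfonate, CC(C)(C)[Si](C)(C)OS(=O)(=O)C(F)(F)F
Why: One-flask triflation–silylation of a terminal 1,2-diol: the primary hydroxyl is sulfonylated selectively at −78 °C and the secondary hydroxyl is then silylated, with no bond to C2 broken.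

**Step 9**
Reactants: 7 (4S,6S)-4-[(tert-butyldimethylsilyl)oxy]-6-(1-ethoxyethoxy)cyclohex-2-en-1-one; 12 (2S,10Z)-2-[(tert-butyldimethylsilyl)oxy]heptadec-10-en-1-yl trifluoromethanesulfonate
Product: 14 (4S,6R)-4-[(tert-butyldimethylsilyl)oxy]-6-{(2S,10Z)-2-[(tert-butyldimethylsilyl)oxy]heptadec-10-en-1-yl}-6-(1-ethoxyethoxy)cyclohex-2-en-1-one, via lithium dienolate 13 (not isolated)
Conditions: LDA (1.05 equiv), THF, −78 °C (7 added to the base); then 12 (1.3 equiv) in THF, −78 → −40 °C
Reagents that add atoms: none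
Why: LDA removes the single α'-hydrogen (C6–H) of 7 to give the tetrasubstituted 2-oxy cross-conjugated lithium dienolate 13 (O–C1=C6 beside C2=C3), whose C6 displaces triflate from the primary C1' of 12 in an SN2 step that makes the C1'–C6 bond and the oxygenated quaternary centre at once. The closest known reaction type is the C-alkylation of α-alkoxy ketone enolates, and the α'-alkylation of 4-silyloxycyclohex-2-enone enolates, with primary alkyl triflates; no ring is closed. The new stereocentre C6 is set by substrate control from C4: in the half-chair dienolate the C4–OTBS group stands pseudoaxial, 1,3 to C6 across C5, so the electrophile should enter the opposite face, which places the chain trans and the C6 oxygen cis to the C4 oxygen, i.e. (6R). Both C6 epimers and both acetal epimers of 7 converge on the same planar C6, C2' arrives unchanged because substitution takes place at C1' only, and C4 is not touched. The step needs C- over O-alkylation, secured by the lithium counter-ion in THF without dipolar cosolvent and by chelation of lithium between the enolate and acetal oxygens, and α' over γ deprotonation, secured by the kinetic amide base at −78 °C. Substitution should outrun elimination because the triflate is primary and its β-oxygen retards E2.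

**Step 10**
Reactants: 14 (4S,6R)-4-[(tert-butyldimethylsilyl)oxy]-6-{(2S,10Z)-2-[(tert-butyldimethylsilyl)oxy]heptadec-10-en-1-yl}-6-(1-ethoxyethoxy)cyclohex-2-en-1-one
Product: 15 (4S,6R)-4,6-dihydroxy-6-[(2S,10Z)-2-hydroxyheptadec-10-en-1-yl]cyclohex-2-en-1-one
Conditions: 48% aq. HF/MeCN (1:19), 0 °C → rt
Reagents that add atoms: none
Why: Global deprotection: aqueous HF should cleave both Si–O bonds and its mild acidity should hydrolyse the acetal, with no base to trigger an α-ketol shift and no acid strong enough to ionise the carbinols, so no stereocentre is touched.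

**Compound list**

1 | 1,4-dioxaspiro[4.5]dec-6-en-8-one | O=C1C=CC2(CC1)OCCO2 | starting material
2 | (8S)-1,4-dioxaspiro[4.5]dec-6-en-8-ol | O[C@H]1CCC2(OCCO2)C=C1 | intermediate
3 | tert-butyl{[(8S)-1,4-dioxaspiro[4.5]dec-6-en-8-yl]oxy}dimethylsilane | CC(C)(C)[Si](C)(C)O[C@H]1CCC2(OCCO2)C=C1 | intermediate
4 | (4S)-4-[(tert-butyldimethylsilyl)oxy]cyclohex-2-en-1-one | O=C1CC[C@H](O[Si](C)(C)C(C)(C)C)C=C1 | intermediate
5 | potassium dienolate of 4 (O–C1=C6, C2=C3) | [K+].[O-]C1=CC[C@H](O[Si](C)(C)C(C)(C)C)C=C1 | intermediate (not isolated)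
6 | (4S,6S)-4-[(tert-butyldimethylsilyl)oxy]-6-hydroxycyclohex-2-en-1-one (trans isomer expected as major) | O[C@H]1C[C@H](O[Si](C)(C)C(C)(C)C)C=CC1=O | intermediate
7 | (4S,6S)-4-[(tert-butyldimethylsilyl)oxy]-6-(1-ethoxyethoxy)cyclohex-2-en-1-one (acetal epimers) | CCOC(C)O[C@H]1C[C@H](O[Si](C)(C)C(C)(C)C)C=CC1=O | intermediate
8 | (Z)-hexadec-9-enal | CCCCCC/C=C\CCCCCCCC=O | starting material
9 | rac-2-[(Z)-pentadec-8-en-1-yl]oxirane | CCCCCC/C=C\CCCCCCCC1CO1 | intermediate
10 | (2S,10Z)-heptadec-10-ene-1,2-diol | CCCCCC/C=C\CCCCCCC[C@H](O)CO | intermediate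
11 | (2S,10Z)-2-hydroxyheptadec-10-en-1-yl trifluoromethanesulfonate | CCCCCC/C=C\CCCCCCC[C@H](O)COS(=O)(=O)C(F)(F)F | intermediate (not isolated)
12 | (2S,10Z)-2-[(tert-butyldimethylsilyl)oxy]heptadec-10-en-1-yl trifluoromethanesulfonate | CCCCCC/C=C\CCCCCCC[C@H](O[Si](C)(C)C(C)(C)C)COS(=O)(=O)C(F)(F)F | intermediate
13 | lithium dienolate of 7 (O–C1=C6, C2=C3) | [Li+].[O-]C1=C(OC(C)OCC)C[C@H](O[Si](C)(C)C(C)(C)C)C=C1 | intermediate (not isolated)
14 | (4S,6R)-4-[(tert-butyldimethylsilyl)oxy]-6-{(2S,10Z)-2-[(tert-butyldimethylsilyl)oxy]heptadec-10-en-1-yl}-6-(1-ethoxyethoxy)cyclohex-2-en-1-one (acetal epimers) | CCCCCC/C=C\CCCCCCC[C@H](O[Si](C)(C)C(C)(C)C)C[C@@]1(OC(C)OCC)C[C@H](O[Si](C)(C)C(C)(C)C)C=CC1=O | intermediate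
15 | (4S,6R)-4,6-dihydroxy-6-[(2S,10Z)-2-hydroxyheptadec-10-en-1-yl]cyclohex-2-en-1-one | CCCCCC/C=C\CCCCCCC[C@H](O)C[C@@]1(O)C[C@H](O)C=CC1=O | target

**Step count and risks**

Total steps: 10. Longest linear sequence: 7 steps (steps 1, 2, 3, 4, 5, 9, 10).

Steps most likely to fail:

Step 9. The hindered tetrasubstituted enolate may be alkylated on oxygen by the hard triflate, may be protonated or cause elimination in place of substitution, or may show a weak facial bias. The fallback sets out from 7 (with racemic 9) and comes back at 15; it replaces the enolate/triflate union by an aza-enolate/epoxide opening, which cannot alkylate on oxygen. Compound 7 is condensed with N,N-dimethylhydrazine (cat. AcOH, EtOH, rt) to the N,N-dimethylhydrazone F1. Racemic 9 is resolved with the antipodal (S,S)-(salen)Co(III)OAc catalyst (0.55 equiv H2O) and the unreacted (S)-2-[(Z)-pentadec-8-en-1-yl]oxirane F2 is recovered. Metalation of F1 (LDA, THF, −78 → 0 °C) gives the lithium aza-enolate F3, which should open F2 at its terminal carbon, again anti to the C4 silyloxy group, to give the γ-hydroxy hydrazone F4. Mild hydrolysis (aq. Cu(OAc)2, THF, rt) gives the hydroxy ketone F5, which the conditions of step 10 should convert into 15.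

Step 8. The secondary hydroxyl may be triflated as well, or the primary triflate may be lost to attack by the neighbouring free hydroxyl (epoxide formation) before silylation is complete. The fallback sets out from 10 and comes back at 12; it differentiates the two hydroxyls stepwise. PivCl and pyridine (CH2Cl2, 0 °C) give the primary pivalate F6, TBSOTf and 2,6-lutidine give the silyl ether F7, and DIBAL-H (CH2Cl2, −78 °C) frees the primary alcohol F8. Tf2O and 2,6-lutidine at −78 °C then give 12 with the neighbouring oxygen already silylated.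

Step 10. Acid may promote loss of water from the C4 and C6 carbinols with aromatisation to the alkylhydroquinone, or the hindered silyl ethers may be cleaved incompletely. The fallback sets out from 14 and comes back at 15; it separates acetal cleavage from desilylation so that neither needs aqueous acid. Transacetalisation (PPTS, MeOH, 0 °C) removes only the acetal to give the tertiary alcohol F9. Anhydrous, near-neutral fluoride (TASF, DMF, 0 °C, or TBAF buffered with AcOH, THF) should then cleave both silyl ethers to give 15.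

**Further compounds**

F1 | step 9 | (4S,6S)-4-[(tert-butyldimethylsilyl)oxy]-6-(1-ethoxyethoxy)cyclohex-2-en-1-one N,N-dimethylhydrazone | CCOC(C)O[C@H]1C[C@H](O[Si](C)(C)C(C)(C)C)C=CC1=NN(C)C
F2 | step 9 | (S)-2-[(Z)-pentadec-8-en-1-yl]oxirane | CCCCCC/C=C\CCCCCCC[C@H]1CO1
F3 | step 9 | lithium aza-enolate of F1 | [Li+].CN(C)[N-]C1=C(OC(C)OCC)C[C@H](O[Si](C)(C)C(C)(C)C)C=C1
F4 | step 9 | (4S,6R)-4-[(tert-butyldimethylsilyl)oxy]-6-(1-ethoxyethoxy)-6-[(2S,10Z)-2-hydroxyheptadec-10-en-1-yl]cyclohex-2-en-1-one N,N-dimethylhydrazone | CCCCCC/C=C\CCCCCCC[C@H](O)C[C@@]1(OC(C)OCC)C[C@H](O[Si](C)(C)C(C)(C)C)C=CC1=NN(C)C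
F5 | step 9 | (4S,6R)-4-[(tert-butyldimethylsilyl)oxy]-6-(1-ethoxyethoxy)-6-[(2S,10Z)-2-hydroxyheptadec-10-en-1-yl]cyclohex-2-en-1-one | CCCCCC/C=C\CCCCCCC[C@H](O)C[C@@]1(OC(C)OCC)C[C@H](O[Si](C)(C)C(C)(C)C)C=CC1=O
F6 | step 8 | (2S,10Z)-2-hydroxyheptadec-10-en-1-yl pivalate | CCCCCC/C=C\CCCCCCC[C@H](O)COC(=O)C(C)(C)C
F7 | step 8 | (2S,10Z)-2-[(tert-butyldimethylsilyl)oxy]heptadec-10-en-1-yl pivalate | CCCCCC/C=C\CCCCCCC[C@H](O[Si](C)(C)C(C)(C)C)COC(=O)C(C)(C)C
F8 | step 8 | (2S,10Z)-2-[(tert-butyldimethylsilyl)oxy]heptadec-10-en-1-ol | CCCCCC/C=C\CCCCCCC[C@H](O[Si](C)(C)C(C)(C)C)CO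
F9 | step 10 | (4S,6R)-4-[(tert-butyldimethylsilyl)oxy]-6-{(2S,10Z)-2-[(tert-butyldimethylsilyl)oxy]heptadec-10-en-1-yl}-6-hydroxycyclohex-2-en-1-one | CCCCCC/C=C\CCCCCCC[C@H](O[Si](C)(C)C(C)(C)C)C[C@@]1(O)C[C@H](O[Si](C)(C)C(C)(C)C)C=CC1=O
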